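## The problem

Oncostemonol B is a resorcinolic lipid in which two 1,3,5-trisubstituted benzene rings are joined by an unbranched sixteen-carbon chain. Ring A (on C1') carries one acetoxy and one hydroxy group, and ring B (on C16') carries two hydroxy groups. A synthesis must therefore either build the chain between two fully oxygenated arenes or build the arenes at the ends of a preformed chain. There is no stereocentre. The only stereochemical element is the (Z)-alkene C8'=C9', which lies far from every functional group, so no substrate element can control it and the reaction that forms it must fix the geometry by mechanism. The aryl acetate is the most fragile group: it is lost to bases, nucleophiles, organometallic reagents and acidic alcohols, so it must be introduced last. The free resorcinols are acidic and strongly activated toward electrophiles and must be masked during C–C bond formation, while the cis-alkene excludes hydrogenolysis and strongly acidic or radical conditions late in the route. Without the acetyl group the molecule has twofold symmetry about the midpoint of C8'=C9' and all four hydroxyls are equivalent, so placing the acetate is a matter of stoichiometry, not site selectivity. The enabling feature is that the alkene sits at the exact centre of the chain between two identical 7-arylheptyl arms (C1'–C7' and C10'–C16'). C8' and C9' can therefore come from one two-carbon unit, and one ω-arylheptyl halide can serve as both nucleophile and electrophile.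

## Retrosynthesis

The acetyl C–O bond of 13 is cut first, giving the symmetric tetraphenol 12. This cut is preferred over carrying an ester through the synthesis because no aryl acetate would survive the organometallic chain assembly. Since the four hydroxyls of 12 are symmetry-equivalent, the forward reaction needs only a controlled single acylation, not a choice between different sites.

The four O–H groups of 12 are then masked as methoxymethyl ethers, giving 11. Acetals are chosen over their neighbours for three reasons: methyl ethers would need a harsh Lewis-acidic or thiolate cleavage next to the cis-alkene, benzyl ethers would need hydrogenolysis, and aryl silyl ethers are less reliable toward alkyllithium reagents. The forward step is a mild acid-catalysed alcoholysis that leaves a 1,2-dialkyl alkene untouched.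

The key cut removes C7'–C8' and C9'–C10' from 11 together, giving two molecules of iodide 6 and acetylene 7. Cutting across C8'=C9' instead (an olefination) would require two different C8 arms and would not guarantee the geometry. An alkyne route would need a separate semi-reduction. The chosen cut halves the molecule, uses one arm twice and lets the syn addition of an organocopper reagent to 7 set the Z geometry. The forward reaction must convert 6 into alkyllithium 8 and cuprate 9 without touching the acetal-flanked ring position, insert exactly one molecule of 7 per alkyl group to give alkenylcuprate 10, and alkylate 10 with more 6 with retention.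

Iodide 6 is traced by halide exchange to bromide 5, and the aryl–C1' bond of 5 is cut to give the aryl Grignard reagent 4 and the symmetric dihalide 3. This sp2–sp3 cut is preferred to a benzylic C1'–C2' cut because it uses a commercial C7 unit directly and needs no benzylic anion next to acetal directing groups. The forward coupling must stop after one end of 3 has reacted, which an excess of 3 ensures.

Grignard reagent 4 comes from aryl bromide 2, and removing the two acetal groups of 2 gives commercial 1. The forward step is a routine double etherification, and the substitution pattern of both rings is bought with 1 and never has to be controlled.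

## Roads not taken

Alternative 1: Both arenes are opened instead of the chain. Each ring is traced to a 3,5,7-triketo ester, so the whole skeleton becomes the bis(triketo ester) A2, built by chain extension at both carboxyl groups of the cis-C18 diacid A3.
- Forward key step: base would trigger at each end an intramolecular aldol condensation of C2 onto the C7 ketone, then dehydration and enolisation, closing both benzene rings to give the bis(resorcylate) A1.
- Merits: the Z-alkene is bought with A3 and never has to be made; both rings form in one operation; no phenol protection is needed.
- Weak points: A2 is a hexacarbonyl compound open to other closures (Claisen-type C-acylation to acylphloroglucinols, lactonisation to pyrones), and both ends must cyclise in the same sense. A1 still carries two ester groups, so saponification and decarboxylation are needed before 12 is reached. The monoacetylation problem is unchanged.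
- Comparison: in alkene geometry this road is better than the chosen plan, which must create the Z double bond itself. The chosen plan offers instead stable, chromatographable intermediates, a shorter sequence and no dependence on the regiochemistry of a polyketide-type cyclisation.

Alternative 2: Each resorcinol ring is cut at three ring C–C bonds into a cyclobutenone and an alkoxyalkyne, leading to the chain-linked bis(cyclobutenone) A5 and ethoxyacetylene A6.
- Forward key step: on heating, each four-membered ring would open to a vinylketene, add A6, reopen, undergo 6π electrocyclisation and tautomerise to the bis(3-ethoxyphenol) A4.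
- Merits: the 1,3,5-pattern is dictated by the mechanism; the neutral thermal conditions tolerate the cis-alkene; A4 arrives with one free and one etherified oxygen on each ring.
- Weak points: A5 has two strained enones at the ends of a chain that must already contain the Z-alkene, and the usual ketene-based routes to cyclobutenones would also attack that alkene. A6 is costly and volatile. The ethyl ethers of A4 need a strong Lewis acid or a hot thiolate for cleavage, which threatens the alkene and cannot be done in the presence of an aryl acetate, so the built-in differentiation of the oxygens cannot be used.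
- Comparison: ring regiochemistry is equally secure in both plans, since here it is purchased with 1. The chosen plan is shorter, creates the alkene in its key step and ends with a mild deprotection.

Alternative 3: The two benzylic bonds C1'–C2' and C15'–C16' are cut, giving two molecules of orcinol dimethyl ether A8 and the cis-C14 dibromide A9.
- Forward key step: lateral metalation of A8 with a mixed lithium–potassium amide base and twofold SN2 displacement on A9 would give the tetramethyl ether A7.
- Merits: A8 is much cheaper than 1 and needs no protection step; the union is highly convergent and uses the symmetry as fully as the chosen plan does.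
- Weak points: A9 already contains the Z-alkene and needs its own multistep synthesis, so the stereochemical problem is only relocated. The strongly basic benzylic anion can eliminate HBr from a primary bromide, and ring metalation between the methoxy groups competes unless the anion is fully equilibrated. The four methyl ethers of A7 require a harsh final cleavage next to the alkene.
- Comparison: in cost of the aromatic building block and in convergence this road is at least equal to the chosen plan. The chosen plan offers instead an alkene formed in the chain-forming step itself with mechanistically fixed geometry, a single arm used twice, and acid-labile protecting groups.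

Key step: step 4

Remark: chain atoms are numbered C1' (on the acetoxy-bearing ring A) to C16' (on ring B). Equivalents in step 4 are counted per CuBr·SMe2. Because all four hydroxyls of 12 are equivalent, acetylation of any one gives the target.

## Route

Step 1
Reactants: 1 5-bromobenzene-1,3-diol
Product: 2 1-bromo-3,5-bis(methoxymethoxy)benzene
Conditions: MOMCl (2.5 equiv), i-Pr2NEt (3 equiv), CH2Cl2, 0 °C → rt
Reagents that add atoms: chloromethyl methyl ether, COCCl
Why: Double O-alkylation of the phenols by the reactive α-chloro ether under amine base (methoxymethyl ether formation); the aryl bromide is inert and the hard electrophile gives no C-alkylation.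

Step 2
Reactants: 2 1-bromo-3,5-bis(methoxymethoxy)benzene; 3 1,7-dibromoheptane
Product: 5 1-(7-bromoheptyl)-3,5-bis(methoxymethoxy)benzene, via arylmagnesium bromide 4 (not isolated)
Conditions: Mg, THF, reflux; then 3 (3 equiv), Li2CuCl4 (5 mol %), THF, −10 °C → rt
Reagents that add atoms: none
Why: Magnesium insertion gives Grignard reagent 4, and the Li2CuCl4-catalysed sp2–sp3 cross-coupling of aryl Grignard reagents with primary bromides (Kochi-type coupling) proceeds at low temperature in the presence of acetals. The threefold excess of 3 should suppress reaction at both ends, and unreacted 3 is recovered by distillation.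

Step 3
Reactants: 5 1-(7-bromoheptyl)-3,5-bis(methoxymethoxy)benzene
Product: 6 1-(7-iodoheptyl)-3,5-bis(methoxymethoxy)benzene
Conditions: NaI (3 equiv), acetone, reflux
Reagents that add atoms: sodium iodide, [Na+].[I-]
Why: Finkelstein exchange driven by precipitation of NaBr; the iodide is needed both for clean iodine–lithium exchange and as the better electrophile toward the alkenylcuprate.

Step 4
Reactants: 6 1-(7-iodoheptyl)-3,5-bis(methoxymethoxy)benzene; 7 acetylene
Product: 11 (Z)-1,16-bis[3,5-bis(methoxymethoxy)phenyl]hexadec-8-ene, via alkyllithium 8 (not isolated), via lithium dialkylcuprate 9 (not isolated), via lithium bis[(Z)-alkenyl]cuprate 10 (not isolated)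
Conditions: 6 (2 equiv), t-BuLi (4.1 equiv), Et2O/pentane, −78 °C; CuBr·SMe2 (1 equiv), Et2O, −40 °C; 7 (2 equiv), −50 → −25 °C; then 6 (2 equiv), HMPA, P(OEt)3, THF, −40 °C → rt
Reagents that add atoms: none
Why: Iodine–lithium exchange with two equivalents of tert-butyllithium at −78 °C is much faster than deprotonation of the ring position between the two acetal oxygens and gives 8, which CuBr·SMe2 converts into the Gilman-type cuprate 9. Each alkyl group of 9 then adds across one molecule of acetylene through a four-centre syn transition state, forming C7'–C8' and giving 10; this is the Normant carbocupration of acetylene, the closest known reaction type and the classical entry to (Z)-alkene pheromone chains. In THF with HMPA and P(OEt)3 both alkenyl ligands of 10 should be alkylated by further primary iodide 6 with retention at the sp2 carbon, forming C9'–C10'. No ring is closed and no stereocentre is created; the Z geometry of C8'=C9' follows from the syn addition and is kept because the alkenylcuprate is configurationally stable while cold. The step needs a single acetylene insertion per alkyl group, which is secured by a measured two equivalents of acetone-free acetylene introduced at −50 °C, where a second insertion into the less reactive alkenyl–copper bond is slow. It also needs the acetal groups to stay out of the chemistry, which they should because organocopper reagents do not attack MOM ethers and the basic alkyllithium exists only at −78 °C. Because nucleophile and electrophile derive from the same iodide, no cross- versus homo-coupling issue arises and one operation delivers the whole C16 chain.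

Step 5
Reactants: 11 (Z)-1,16-bis[3,5-bis(methoxymethoxy)phenyl]hexadec-8-ene
Product: 12 5,5'-[(Z)-hexadec-8-ene-1,16-diyl]bis(benzene-1,3-diol)
Conditions: HCl (2 M), MeOH/THF, 45 °C
Reagents that add atoms: none
Why: Acid-catalysed acetal methanolysis releases the four phenols and removes the MOM carbons as dimethoxymethane, which keeps the formaldehyde equivalent away from the electron-rich rings. A 1,2-dialkyl alkene neither adds HCl nor isomerises under these dilute conditions.

Step 6
Reactants: 12 5,5'-[(Z)-hexadec-8-ene-1,16-diyl]bis(benzene-1,3-diol)
Product: 13 3-[(Z)-16-(3,5-dihydroxyphenyl)hexadec-8-en-1-yl]-5-hydroxyphenyl acetate (oncostemonol B)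
Conditions: Ac2O (1.0 equiv, slow addition), pyridine, THF, 0 °C
Reagents that add atoms: acetic anhydride, CC(=O)OC(C)=O
Why: Pyridine-mediated O-acylation of a phenol; the four hydroxyls are symmetry-equivalent, so any single acetylation gives 13 and only the degree of acylation must be controlled. Slow addition of one equivalent, chromatographic separation, and recycling of recovered 12 and of over-acetylated fractions (after K2CO3/MeOH methanolysis back to 12) should make this statistical step workable.

## Compound list

1 | 5-bromobenzene-1,3-diol | Oc1cc(O)cc(Br)c1 | starting material
2 | 1-bromo-3,5-bis(methoxymethoxy)benzene | COCOc1cc(OCOC)cc(Br)c1 | intermediate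
3 | 1,7-dibromoheptane | BrCCCCCCCBr | starting material
4 | [3,5-bis(methoxymethoxy)phenyl]magnesium bromide | COCOc1cc(OCOC)cc([Mg]Br)c1 | intermediate
5 | 1-(7-bromoheptyl)-3,5-bis(methoxymethoxy)benzene | COCOc1cc(OCOC)cc(CCCCCCCBr)c1 | intermediate
6 | 1-(7-iodoheptyl)-3,5-bis(methoxymethoxy)benzene | COCOc1cc(OCOC)cc(CCCCCCCI)c1 | intermediate
7 | acetylene | C#C | starting material
8 | {7-[3,5-bis(methoxymethoxy)phenyl]heptyl}lithium | [Li]CCCCCCCc1cc(OCOC)cc(OCOC)c1 | intermediate
9 | lithium bis{7-[3,5-bis(methoxymethoxy)phenyl]heptyl}cuprate | [Li+].COCOc1cc(OCOC)cc(CCCCCCC[Cu-]CCCCCCCc2cc(OCOC)cc(OCOC)c2)c1 | intermediate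
10 | lithium bis{(Z)-9-[3,5-bis(methoxymethoxy)phenyl]non-1-en-1-yl}cuprate | [Li+].[Cu-](/C=C\CCCCCCCc1cc(OCOC)cc(OCOC)c1)/C=C\CCCCCCCc1cc(OCOC)cc(OCOC)c1 | intermediate
11 | (Z)-1,16-bis[3,5-bis(methoxymethoxy)phenyl]hexadec-8-ene | COCOc1cc(OCOC)cc(CCCCCCC/C=C\CCCCCCCc2cc(OCOC)cc(OCOC)c2)c1 | intermediate
12 | 5,5'-[(Z)-hexadec-8-ene-1,16-diyl]bis(benzene-1,3-diol) | Oc1cc(O)cc(CCCCCCC/C=C\CCCCCCCc2cc(O)cc(O)c2)c1 | intermediate
13 | 3-[(Z)-16-(3,5-dihydroxyphenyl)hexadec-8-en-1-yl]-5-hydroxyphenyl acetate (oncostemonol B) | CC(=O)Oc1cc(O)cc(CCCCCCC/C=C\CCCCCCCc2cc(O)cc(O)c2)c1 | target

## Step count and risk assessment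

Total step count: 6. Longest linear sequence: 6 steps (1 → 2 → 5 → 6 → 11 → 12 → 13); 3 and 7 enter as commercial materials.

**Step 4 (key step).**
- What may go wrong: the alkylation of the alkenylcuprate may be slow or incomplete. Only one of the two alkenyl ligands may be transferred, and the remainder is protonated on work-up to a terminal alkene. The long-chain iodide is a modest electrophile and the alkenylcuprate loses configurational and thermal stability if warmed to force the reaction. A second concern is proton abstraction from the ring position between the two acetal groups while the alkyllithium is present, which would waste the nucleophile.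
- Fallback (sets out from cuprate 10 and iodide 6, returns at 11): the two bonds are still made at the same places, but in two operations.
  - Cuprate 10, generated from 6 and 7 as in the first half of step 4, is quenched with iodine at −50 °C, which should give 1-[(Z)-9-iodonon-8-en-1-yl]-3,5-bis(methoxymethoxy)benzene F1 with retention.
  - A second portion of 6 is converted with zinc dust and LiCl in THF into {7-[3,5-bis(methoxymethoxy)phenyl]heptyl}zinc iodide F2.
  - F2 is coupled with F1 under Pd(PPh3)4 catalysis (Negishi sp3–sp2 coupling, retention at the alkenyl carbon) to give 11.
  - The organozinc route also avoids any alkyllithium in the presence of the electrophile arm.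

**Step 6.**
- What may go wrong: non-selective multiple acylation. The four hydroxyls are equivalent and react independently, so a single pass has a calculated statistical ceiling of about 42 % monoacetate, and the polar mono-, di- and unacetylated phenols may be hard to separate.
- Fallback (sets out from 1, uses 3 and cuprate 10, returns at 13): the two arms are made different before the key step, so the acetate is placed by protecting-group logic.
  - Reaction of 1 with one equivalent of chloromethyl methyl ether gives 3-bromo-5-(methoxymethoxy)phenol F3. The statistical event is thereby moved to the cheapest compound; recovered 1 is reused and the bis-ether 2 formed alongside feeds the normal route.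
  - Silylation with TIPSCl and imidazole gives [3-bromo-5-(methoxymethoxy)phenoxy]tri(propan-2-yl)silane F4.
  - Magnesium insertion gives {3-(methoxymethoxy)-5-[tri(propan-2-yl)silyloxy]phenyl}magnesium bromide F5, which is coupled with excess 3 under Li2CuCl4 catalysis to [3-(7-bromoheptyl)-5-(methoxymethoxy)phenoxy]tri(propan-2-yl)silane F6.
  - NaI in acetone gives [3-(7-iodoheptyl)-5-(methoxymethoxy)phenoxy]tri(propan-2-yl)silane F7.
  - Alkenylcuprate 10, prepared from 6 and 7 as in step 4, is alkylated with F7 instead of 6 to give (Z)-1-[3,5-bis(methoxymethoxy)phenyl]-16-{3-(methoxymethoxy)-5-[tri(propan-2-yl)silyloxy]phenyl}hexadec-8-ene F8.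
  - Tetrabutylammonium fluoride removes the single silyl group to give 3-{(Z)-16-[3,5-bis(methoxymethoxy)phenyl]hexadec-8-en-1-yl}-5-(methoxymethoxy)phenol F9.
  - Complete acetylation (Ac2O, pyridine) gives 3-{(Z)-16-[3,5-bis(methoxymethoxy)phenyl]hexadec-8-en-1-yl}-5-(methoxymethoxy)phenyl acetate F10.
  - The three MOM groups are finally cleaved with ZnBr2 and propane-1-thiol in CH2Cl2 at 0 °C, non-basic and non-alcoholic conditions that should spare the aryl acetate and the alkene, giving 13.
  - The price is a longer, non-symmetric sequence.

**Step 2.**
- What may go wrong: sluggish magnesium insertion into the electron-rich, chelating aryl bromide; homocoupling of the Grignard reagent; and a second coupling at the far end of the dihalide, giving a 1,7-diarylheptane that consumes two aryl units.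
- Fallback (sets out from 2, returns at 6): the aryl–chain bond is made by palladium catalysis with a chain that has only one reactive end.
  - Sonogashira coupling of 2 with hept-6-yn-1-ol (PdCl2(PPh3)2, CuI, Et3N, 70 °C) gives 7-[3,5-bis(methoxymethoxy)phenyl]hept-6-yn-1-ol F11.
  - Hydrogenation over Pd/C gives 7-[3,5-bis(methoxymethoxy)phenyl]heptan-1-ol F12.
  - Appel iodination (I2, PPh3, imidazole, CH2Cl2) gives 6 directly, bypassing 5.

## Further compounds

F1 | step 4 | 1-[(Z)-9-iodonon-8-en-1-yl]-3,5-bis(methoxymethoxy)benzene | COCOc1cc(OCOC)cc(CCCCCCC/C=C\I)c1
F2 | step 4 | {7-[3,5-bis(methoxymethoxy)phenyl]heptyl}zinc iodide | COCOc1cc(OCOC)cc(CCCCCCC[Zn]I)c1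
F3 | step 6 | 3-bromo-5-(methoxymethoxy)phenol | COCOc1cc(O)cc(Br)c1
F4 | step 6 | [3-bromo-5-(methoxymethoxy)phenoxy]tri(propan-2-yl)silane | COCOc1cc(O[Si](C(C)C)(C(C)C)C(C)C)cc(Br)c1
F5 | step 6 | {3-(methoxymethoxy)-5-[tri(propan-2-yl)silyloxy]phenyl}magnesium bromide | COCOc1cc(O[Si](C(C)C)(C(C)C)C(C)C)cc([Mg]Br)c1
F6 | step 6 | [3-(7-bromoheptyl)-5-(methoxymethoxy)phenoxy]tri(propan-2-yl)silane | COCOc1cc(O[Si](C(C)C)(C(C)C)C(C)C)cc(CCCCCCCBr)c1
F7 | step 6 | [3-(7-iodoheptyl)-5-(methoxymethoxy)phenoxy]tri(propan-2-yl)silane | COCOc1cc(O[Si](C(C)C)(C(C)C)C(C)C)cc(CCCCCCCI)c1
F8 | step 6 | (Z)-1-[3,5-bis(methoxymethoxy)phenyl]-16-{3-(methoxymethoxy)-5-[tri(propan-2-yl)silyloxy]phenyl}hexadec-8-ene | COCOc1cc(OCOC)cc(CCCCCCC/C=C\CCCCCCCc2cc(OCOC)cc(O[Si](C(C)C)(C(C)C)C(C)C)c2)c1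
F9 | step 6 | 3-{(Z)-16-[3,5-bis(methoxymethoxy)phenyl]hexadec-8-en-1-yl}-5-(methoxymethoxy)phenol | COCOc1cc(OCOC)cc(CCCCCCC/C=C\CCCCCCCc2cc(O)cc(OCOC)c2)c1
F10 | step 6 | 3-{(Z)-16-[3,5-bis(methoxymethoxy)phenyl]hexadec-8-en-1-yl}-5-(methoxymethoxy)phenyl acetate | COCOc1cc(OCOC)cc(CCCCCCC/C=C\CCCCCCCc2cc(OC(C)=O)cc(OCOC)c2)c1
F11 | step 2 | 7-[3,5-bis(methoxymethoxy)phenyl]hept-6-yn-1-ol | COCOc1cc(OCOC)cc(C#CCCCCCO)c1
F12 | step 2 | 7-[3,5-bis(methoxymethoxy)phenyl]heptan-1-ol | COCOc1cc(OCOC)cc(CCCCCCCO)c1
A1 | alternative 1 | dimethyl 6,6'-[(Z)-hexadec-8-ene-1,16-diyl]bis(2,4-dihydroxybenzoate) | COC(=O)c1c(O)cc(O)cc1CCCCCCC/C=C\CCCCCCCc1cc(O)cc(O)c1C(=O)OC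
A2 | alternative 1 | dimethyl (Z)-3,5,7,24,26,28-hexaoxotriacont-15-enedioate | COC(=O)CC(=O)CC(=O)CC(=O)CCCCCCC/C=C\CCCCCCCC(=O)CC(=O)CC(=O)CC(=O)OC
A3 | alternative 1 | (Z)-octadec-9-enedioic acid | OC(=O)CCCCCCC/C=C\CCCCCCCC(=O)O
A4 | alternative 2 | 5,5'-[(Z)-hexadec-8-ene-1,16-diyl]bis(3-ethoxyphenol) | CCOc1cc(O)cc(CCCCCCC/C=C\CCCCCCCc2cc(O)cc(OCC)c2)c1
A5 | alternative 2 | 3,3'-[(Z)-hexadec-8-ene-1,16-diyl]bis(cyclobut-2-en-1-one) | O=C1CC(CCCCCCC/C=C\CCCCCCCC2=CC(=O)C2)=C1
A6 | alternative 2 | ethoxyacetylene (ethoxyethyne) | CCOC#C
A7 | alternative 3 | (Z)-1,16-bis(3,5-dimethoxyphenyl)hexadec-8-ene | COc1cc(OC)cc(CCCCCCC/C=C\CCCCCCCc2cc(OC)cc(OC)c2)c1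
A8 | alternative 3 | 1,3-dimethoxy-5-methylbenzene (orcinol dimethyl ether) | COc1cc(OC)cc(C)c1
A9 | alternative 3 | (Z)-1,14-dibromotetradec-7-ene | BrCCCCCC/C=C\CCCCCCBr
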